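**Plan**
- Retrosynthesis: the aldehyde is unmasked last from a dioxolane. The azulene is traced back to a dihydroazulene (dehydrogenation), the C1'–CH3 bond to an enol triflate (cross-coupling), and the triflate to a bicyclic ketone. Primed locants: C1' methyl, C3' bonded to indenone C2, C3a', C4' methyl, C7' isopropyl, C8', C8a'.
- Enabling feature: the seven-membered ring (C3a', C4'–CH3, C5', C6', C7'–isopropyl, C8', C8a') is a p-cymene ring with methyl and isopropyl still para-related and one carbon, C8a', inserted between the old ipso (C3a') and ortho (C8') carbons. The five-membered ring is the tether C1'(=O)–C2'–C3' of a diazoketone. The core is therefore cut at C8a'–C3a' and C8a'–C8'.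
- Further cuts: C8a'–C1' (acylation of diazomethane), C3'–aryl (conjugate addition of a cymene boronate), indenone C2–vinyl (Heck), and the five-membered ring on ring A (Friedel–Crafts acylation/Nazarov closure on 4-bromotoluene).
- Forward: indanone on ring A, then 2-bromoindenone, dienoate, aryl addition and diazoketone. One step then closes the cyclopentanone and expands the benzene ring; triflate, methyl coupling, dehydrogenation and deprotection follow.
- Stereochemistry: the target has no stereocentre. The benzylic centre (racemic) and C8a' are both destroyed on the way to the azulene.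

Key step: step 10

Remark: chiral intermediates are racemic and each SMILES shows one enantiomer; the hindered azulene–indenone axis is not treated as a stereo element.

**Route**

Step 1
Reactants: 1 4-bromotoluene; 2 (E)-but-2-enoyl chloride
Product: 4 4-bromo-3,7-dimethylindan-1-one (racemic), via aryl propenyl ketone 3 (not isolated)
Conditions: AlCl3 (1.2 equiv), CH2Cl2, 0 °C to rt; aqueous work-up, then CF3SO3H, ClCH2CH2Cl, 60 °C
Reagents that add atoms: none
Why: Friedel–Crafts acylation ortho to the activating methyl group, then acid-mediated Nazarov-type cyclisation onto the only free ortho carbon (next to bromine), should give the indanone with C=O peri to methyl and the C3 methyl peri to bromine.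

Step 2
Reactants: 4 4-bromo-3,7-dimethylindan-1-one
Product: 5 3,7-dimethyl-1-oxoindane-4-carbaldehyde (racemic)
Conditions: Pd(OAc)2 (1 mol %), PAd2(n-Bu) (3 mol %), TMEDA, CO/H2 (1:1, 5 bar), toluene, 100 °C
Reagents that add atoms: carbon monoxide, [C-]#[O+]
Why: Palladium-catalysed reductive carbonylation (formylation) of aryl bromides with synthesis gas tolerates ketones and ortho substitution, so bromide is exchanged for CHO without touching the indanone.

Step 3
Reactants: 5 3,7-dimethyl-1-oxoindane-4-carbaldehyde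
Product: 7 2-bromo-3,7-dimethyl-1-oxo-1H-indene-4-carbaldehyde, via gem-dibromoindanone 6 (not isolated)
Conditions: Br2 (2.1 equiv), AcOH, HBr (cat.), rt to 50 °C, dark; concentrate, then Et3N, CH2Cl2, 0 °C
Reagents that add atoms: bromine, BrBr
Why: Acid-catalysed α,α-dibromination at C2 (the only enolisable position) followed by E2 dehydrobromination, which can only use H-3, should give the 2-bromoindenone with the double bond fixed at C2=C3.

Step 4
Reactants: 7 2-bromo-3,7-dimethyl-1-oxo-1H-indene-4-carbaldehyde
Product: 8 2-bromo-4-(1,3-dioxolan-2-yl)-3,7-dimethyl-1H-inden-1-one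
Conditions: ethylene glycol (1.5 equiv), p-TsOH·H2O (cat.), benzene, reflux, Dean–Stark
Reagents that add atoms: ethylene glycol, OCCO
Why: Acid-catalysed acetalisation is selective for the aryl aldehyde over the hindered conjugated indenone carbonyl and masks CHO against the boron, diazomethane, amide-base and organozinc reagents used later.

Step 5
Reactants: 8 2-bromo-4-(1,3-dioxolan-2-yl)-3,7-dimethyl-1H-inden-1-one; 9 methyl acrylate
Product: 10 methyl (E)-3-[4-(1,3-dioxolan-2-yl)-3,7-dimethyl-1-oxo-1H-inden-2-yl]prop-2-enoate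
Conditions: Pd(OAc)2 (5 mol %), n-Bu4NCl, NaHCO3, DMF, 60 °C
Reagents that add atoms: none
Why: Heck reaction of the activated α-bromo enone C–Br bond with an acrylate (oxidative addition, syn insertion, syn β-hydride elimination) should give the E-dienoate.

Step 6
Reactants: 11 2-bromo-4-isopropyl-1-methylbenzene
Product: 12 2-(5-isopropyl-2-methylphenyl)-4,4,5,5-tetramethyl-1,3,2-dioxaborolane
Conditions: B2pin2 (1.1 equiv), PdCl2(dppf) (3 mol %), KOAc, 1,4-dioxane, 90 °C
Reagents that add atoms: bis(pinacolato)diboron, CC1(C)OB(OC1(C)C)B1OC(C)(C)C(C)(C)O1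
Why: Miyaura borylation turns the commercial bromocymene (bromine ortho to methyl, meta to isopropyl) into the aryl boronate with the substitution pattern needed for C4' and C7'.

Step 7
Reactants: 10 methyl (E)-3-[4-(1,3-dioxolan-2-yl)-3,7-dimethyl-1-oxo-1H-inden-2-yl]prop-2-enoate; 12 2-(5-isopropyl-2-methylphenyl)-4,4,5,5-tetramethyl-1,3,2-dioxaborolane
Product: 13 methyl 3-[4-(1,3-dioxolan-2-yl)-3,7-dimethyl-1-oxo-1H-inden-2-yl]-3-(5-isopropyl-2-methylphenyl)propanoate (racemic)
Conditions: [Rh(cod)(OH)]2 (3 mol %), K3PO4 (1 equiv), 1,4-dioxane/H2O (10:1), 60 °C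
Reagents that add atoms: none
Why: Rhodium-catalysed conjugate addition of an arylboron reagent (Hayashi–Miyaura type) should put the aryl group on the β-carbon of the disubstituted acrylate, the tetrasubstituted indenone C=C being inert to aryl–rhodium insertion; the achiral catalyst gives the benzylic stereocentre as a racemate.

Step 8
Reactants: 13 methyl 3-[4-(1,3-dioxolan-2-yl)-3,7-dimethyl-1-oxo-1H-inden-2-yl]-3-(5-isopropyl-2-methylphenyl)propanoate
Product: 14 3-[4-(1,3-dioxolan-2-yl)-3,7-dimethyl-1-oxo-1H-inden-2-yl]-3-(5-isopropyl-2-methylphenyl)propanoic acid (racemic)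
Conditions: LiOH·H2O (3 equiv), THF/MeOH/H2O (3:1:1), 0 °C to rt; then 0.5 M HCl to pH 5 at 0 °C
Reagents that add atoms: lithium hydroxide, [Li+].[OH-]
Why: Saponification of the unhindered methyl ester should leave the dioxolane and the fully substituted indenone untouched.

Step 9
Reactants: 14 3-[4-(1,3-dioxolan-2-yl)-3,7-dimethyl-1-oxo-1H-inden-2-yl]-3-(5-isopropyl-2-methylphenyl)propanoic acid
Product: 16 1-diazo-4-[4-(1,3-dioxolan-2-yl)-3,7-dimethyl-1-oxo-1H-inden-2-yl]-4-(5-isopropyl-2-methylphenyl)butan-2-one (racemic), via isobutyl carbonic anhydride 15 (not isolated)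
Conditions: i-BuOCOCl, N-methylmorpholine, THF, −15 °C; then CH2N2 (3 equiv), Et2O, −15 °C to rt
Reagents that add atoms: isobutyl chloroformate, CC(C)COC(Cl)=O (retained only in 15); diazomethane, C=[N+]=[N-]
Why: Acylation of diazomethane by a mixed carbonic anhydride (first stage of the Arndt–Eistert sequence) gives the α-diazoketone without HCl, so the acetal should survive, and the tetrasubstituted indenone alkene is a poor dipolarophile.

Step 10
Reactants: 16 1-diazo-4-[4-(1,3-dioxolan-2-yl)-3,7-dimethyl-1-oxo-1H-inden-2-yl]-4-(5-isopropyl-2-methylphenyl)butan-2-one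
Product: 18 3-[4-(1,3-dioxolan-2-yl)-3,7-dimethyl-1-oxo-1H-inden-2-yl]-7-isopropyl-4-methyl-3,8a-dihydroazulen-1(2H)-one (racemic; H-3' and H-8a' cis as drawn), via norcaradiene 17 (not isolated)
Conditions: Rh2(OAc)4 (1 mol %), CH2Cl2, reflux, slow addition of 16, base-washed glassware; filter, concentrate below 25 °C, use at once
Reagents that add atoms: none
Why: Intramolecular Buchner reaction: Rh2(OAc)4 (divalent rhodium) releases N2 from 16, the electrophilic carbenoid carbon (the future C8a') cyclopropanates the ipso–ortho bond of the dialkylbenzene ring to norcaradiene 17, and thermal disrotatory 6π electrocyclic opening of the old ipso–ortho bond gives cycloheptatriene 18. The closest known reaction type is the Rh2(OAc)4-catalysed cyclisation of 1-diazo-4-arylbutan-2-ones, including members branched at the benzylic carbon, to 3,8a-dihydroazulen-1(2H)-ones. The five-membered ring closes by attack of the tethered carbenoid on the ipso carbon (bond C8a'–C3a', exo mode through the tether C1'–C2'–C3'), and the seven-membered ring arises by ring expansion, C8a' being inserted between C3a' and C8' when the cyclopropane bond of 17 opens. The one new stereocentre, C8a', is set under substrate control by C3' (the bulky indenonyl group is expected to stay on the side away from the approaching arene face); either epimer serves, because C8a' becomes sp2 in step 11. The step needs site selectivity between the two ipso–ortho bonds, which the ortho methyl group provides by shielding its own side, so that CH3 ends at C4' and isopropyl at C7'. It also needs chemoselectivity for the arene over the indenone, secured because the indenone C2=C3 bond is tetrasubstituted and electron-poor and ylide formation at its carbonyl oxygen would require a seven-membered ring, while acid-free handling keeps 17 and 18 from collapsing to a 2-tetralone.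

Step 11
Reactants: 18 3-[4-(1,3-dioxolan-2-yl)-3,7-dimethyl-1-oxo-1H-inden-2-yl]-7-isopropyl-4-methyl-3,8a-dihydroazulen-1(2H)-one
Product: 19 3-[4-(1,3-dioxolan-2-yl)-3,7-dimethyl-1-oxo-1H-inden-2-yl]-7-isopropyl-4-methyl-2,3-dihydroazulen-1-yl trifluoromethanesulfonate (racemic)
Conditions: KN(SiMe3)2 (1.05 equiv), PhNTf2 (1.1 equiv), THF, −78 °C; crude product used directly
Reagents that add atoms: N-phenylbis(trifluoromethanesulfonimide), O=S(=O)(N(c1ccccc1)S(=O)(=O)C(F)(F)F)C(F)(F)F
Why: Enol triflate formation: deprotonation at the most acidic α-position, the doubly allylic C8a'–H, and O-sulfonylation of the extended enolate should give the C1'=C8a' triflate, which removes the C8a' stereocentre, while the indenone has no α-hydrogen.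

Step 12
Reactants: 19 3-[4-(1,3-dioxolan-2-yl)-3,7-dimethyl-1-oxo-1H-inden-2-yl]-7-isopropyl-4-methyl-2,3-dihydroazulen-1-yl trifluoromethanesulfonate
Product: 20 4-(1,3-dioxolan-2-yl)-2-(7-isopropyl-1,4-dimethyl-2,3-dihydroazulen-3-yl)-3,7-dimethyl-1H-inden-1-one (racemic)
Conditions: MeZnCl (3 equiv), Pd(PPh3)4 (5 mol %), THF, rt to 50 °C; crude product used directly
Reagents that add atoms: methylzinc chloride, C[Zn]Cl
Why: Negishi coupling of an alkenyl triflate with a methylzinc reagent installs the C1' methyl group, and organozinc halides do not add to the indenone carbonyl or disturb the acetal.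

Step 13
Reactants: 20 4-(1,3-dioxolan-2-yl)-2-(7-isopropyl-1,4-dimethyl-2,3-dihydroazulen-3-yl)-3,7-dimethyl-1H-inden-1-one
Product: 21 4-(1,3-dioxolan-2-yl)-2-(7-isopropyl-1,4-dimethylazulen-3-yl)-3,7-dimethyl-1H-inden-1-one
Conditions: chloranil (1.1 equiv), benzene, rt to 50 °C
Reagents that add atoms: none
Why: Quinone dehydrogenation: hydride abstraction from C2' gives a tropylium-type azulenium ion that loses H-3' to form the aromatic azulene, which also erases the last stereocentre.

Step 14
Reactants: 21 4-(1,3-dioxolan-2-yl)-2-(7-isopropyl-1,4-dimethylazulen-3-yl)-3,7-dimethyl-1H-inden-1-one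
Product: 22 2-(7-isopropyl-1,4-dimethylazulen-3-yl)-3,7-dimethyl-1-oxo-1H-indene-4-carbaldehyde (CNP0233877.0)
Conditions: 1 M HCl, THF, rt
Reagents that add atoms: water, O
Why: Acid-catalysed hydrolysis of the aryl dioxolane frees the aldehyde, and the azulene has both five-ring α-positions substituted, so acid-mediated condensation with the aldehyde is not expected.

**Compound list**

1 | 4-bromotoluene | Cc1ccc(Br)cc1 | starting material
2 | (E)-but-2-enoyl chloride | C/C=C/C(Cl)=O | starting material
3 | (E)-1-(5-bromo-2-methylphenyl)but-2-en-1-one | C/C=C/C(=O)c1cc(Br)ccc1C | intermediate (not isolated)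
4 | 4-bromo-3,7-dimethylindan-1-one, racemic | C[C@@H]1CC(=O)c2c(C)ccc(Br)c21 | intermediate
5 | 3,7-dimethyl-1-oxoindane-4-carbaldehyde, racemic | C[C@@H]1CC(=O)c2c(C)ccc(C=O)c21 | intermediate
6 | 2,2-dibromo-3,7-dimethyl-1-oxoindane-4-carbaldehyde, racemic | C[C@@H]1C(Br)(Br)C(=O)c2c(C)ccc(C=O)c21 | intermediate (not isolated)
7 | 2-bromo-3,7-dimethyl-1-oxo-1H-indene-4-carbaldehyde | CC1=C(Br)C(=O)c2c(C)ccc(C=O)c21 | intermediate
8 | 2-bromo-4-(1,3-dioxolan-2-yl)-3,7-dimethyl-1H-inden-1-one | CC1=C(Br)C(=O)c2c(C)ccc(C3OCCO3)c21 | intermediate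
9 | methyl acrylate | C=CC(=O)OC | starting material
10 | methyl (E)-3-[4-(1,3-dioxolan-2-yl)-3,7-dimethyl-1-oxo-1H-inden-2-yl]prop-2-enoate | COC(=O)/C=C/C1=C(C)c2c(C3OCCO3)ccc(C)c2C1=O | intermediate
11 | 2-bromo-4-isopropyl-1-methylbenzene | Cc1ccc(C(C)C)cc1Br | starting material
12 | 2-(5-isopropyl-2-methylphenyl)-4,4,5,5-tetramethyl-1,3,2-dioxaborolane | Cc1ccc(C(C)C)cc1B1OC(C)(C)C(C)(C)O1 | intermediate
13 | methyl 3-[4-(1,3-dioxolan-2-yl)-3,7-dimethyl-1-oxo-1H-inden-2-yl]-3-(5-isopropyl-2-methylphenyl)propanoate, racemic | COC(=O)C[C@H](c1cc(C(C)C)ccc1C)C1=C(C)c2c(C3OCCO3)ccc(C)c2C1=O | intermediate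
14 | 3-[4-(1,3-dioxolan-2-yl)-3,7-dimethyl-1-oxo-1H-inden-2-yl]-3-(5-isopropyl-2-methylphenyl)propanoic acid, racemic | OC(=O)C[C@H](c1cc(C(C)C)ccc1C)C1=C(C)c2c(C3OCCO3)ccc(C)c2C1=O | intermediate
15 | isobutyl carbonic anhydride of acid 14, racemic | CC(C)COC(=O)OC(=O)C[C@H](c1cc(C(C)C)ccc1C)C1=C(C)c2c(C3OCCO3)ccc(C)c2C1=O | intermediate (not isolated)
16 | 1-diazo-4-[4-(1,3-dioxolan-2-yl)-3,7-dimethyl-1-oxo-1H-inden-2-yl]-4-(5-isopropyl-2-methylphenyl)butan-2-one, racemic | [N-]=[N+]=CC(=O)C[C@H](c1cc(C(C)C)ccc1C)C1=C(C)c2c(C3OCCO3)ccc(C)c2C1=O | intermediate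
17 | norcaradiene valence isomer of 18 (cyclopropane C3a'–C8'–C8a' fused to the cyclopentanone and to a cyclohexadiene), racemic | O=C1C[C@@H](C4=C(C)c5c(C6OCCO6)ccc(C)c5C4=O)[C@@]23C(C)=CC=C(C(C)C)[C@@H]2[C@@H]13 | intermediate (not isolated)
18 | 3-[4-(1,3-dioxolan-2-yl)-3,7-dimethyl-1-oxo-1H-inden-2-yl]-7-isopropyl-4-methyl-3,8a-dihydroazulen-1(2H)-one, racemic, H-3'/H-8a' cis | O=C1C[C@@H](C4=C(C)c5c(C6OCCO6)ccc(C)c5C4=O)C2=C(C)C=CC(C(C)C)=C[C@@H]12 | intermediate
19 | 3-[4-(1,3-dioxolan-2-yl)-3,7-dimethyl-1-oxo-1H-inden-2-yl]-7-isopropyl-4-methyl-2,3-dihydroazulen-1-yl trifluoromethanesulfonate, racemic | O=S(=O)(OC1=C2C=C(C(C)C)C=CC(C)=C2[C@H](C3=C(C)c4c(C5OCCO5)ccc(C)c4C3=O)C1)C(F)(F)F | intermediate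
20 | 4-(1,3-dioxolan-2-yl)-2-(7-isopropyl-1,4-dimethyl-2,3-dihydroazulen-3-yl)-3,7-dimethyl-1H-inden-1-one, racemic | CC1=C2C=C(C(C)C)C=CC(C)=C2[C@H](C3=C(C)c4c(C5OCCO5)ccc(C)c4C3=O)C1 | intermediate
21 | 4-(1,3-dioxolan-2-yl)-2-(7-isopropyl-1,4-dimethylazulen-3-yl)-3,7-dimethyl-1H-inden-1-one | CC1=C(c2cc(C)c3cc(C(C)C)ccc(C)c2-3)C(=O)c2c(C)ccc(C3OCCO3)c21 | intermediate
22 | 2-(7-isopropyl-1,4-dimethylazulen-3-yl)-3,7-dimethyl-1-oxo-1H-indene-4-carbaldehyde | CC1=C(c2cc(C)c3cc(C(C)C)ccc(C)c2-3)C(=O)c2c(C)ccc(C=O)c21 | target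

**Step count**

Total: 14 steps. Longest linear sequence: 13 steps (steps 1–5 and 7–14; step 6 is a one-step branch).

**Steps most likely to fail**

Step 11. The amide base may trigger prototropic double-bond migration around the cycloheptatriene, and the heptafulvene-type enolate or triflate may oligomerise before or after O-sulfonylation. The fallback sets out from 18 and brings the methyl group in as a nucleophile. MeTi(OiPr)3 in Et2O/THF is non-basic and selective for the saturated cyclopentanone over the hindered conjugated indenone carbonyl. It should give racemic 3-[4-(1,3-dioxolan-2-yl)-3,7-dimethyl-1-oxo-1H-inden-2-yl]-7-isopropyl-1,4-dimethyl-1,2,3,8a-tetrahydroazulen-1-ol F1. Dehydration with the Burgess reagent (benzene, 50 °C) should give 20 and/or its C1'=C2' isomer, racemic 4-(1,3-dioxolan-2-yl)-2-(7-isopropyl-1,4-dimethyl-3,8a-dihydroazulen-3-yl)-3,7-dimethyl-1H-inden-1-one F2. Chloranil, as in step 13, takes either isomer to 21, where the route is rejoined.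

Step 7. Transfer of the ortho-substituted aryl group to rhodium and its insertion into the hindered β-position may be slow, so that protodeboronation of 12 uses up the boronate. The fallback sets out from 11 and 8 and forms the C2–CH bond by cross-coupling. Heck reaction of 11 with methyl acrylate 9 (Pd(OAc)2, P(o-tol)3, Et3N, MeCN, 80 °C) gives methyl (E)-3-(5-isopropyl-2-methylphenyl)prop-2-enoate F3. Copper-catalysed conjugate borylation (CuCl, NaOt-Bu, bis(2-diphenylphosphinophenyl) ether, B2pin2, MeOH, THF, rt) gives racemic methyl 3-(5-isopropyl-2-methylphenyl)-3-(4,4,5,5-tetramethyl-1,3,2-dioxaborolan-2-yl)propanoate F4. Suzuki–Miyaura coupling of this secondary benzylic boronate with alkenyl bromide 8 (Pd2(dba)3, PPh3, Ag2O, THF, 70 °C) comes back to the route at 13.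

Step 10. The carbenoid may be diverted to the indenone (cyclopropanation of C2=C3 or ylide formation at the carbonyl oxygen) or to the methyl-bearing ipso–ortho bond, or 17 may open to a 2-tetralone under traces of acid instead of ring-expanding. The fallback gives up the ring expansion and sets out from 8. The seven-membered ring is taken ready-made as commercial 7-isopropyl-1,4-dimethylazulene (guaiazulene) F5. It is joined to 8 by palladium-catalysed direct C–H coupling at the free, nucleophilic five-ring position C3 (Pd(OAc)2, CsOAc, N,N-dimethylacetamide, 100 °C), a reaction type known for this azulene with aryl bromides. This gives 21 directly, and the route is rejoined before step 14.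

**Further compounds**

F1 | step 11 | 3-[4-(1,3-dioxolan-2-yl)-3,7-dimethyl-1-oxo-1H-inden-2-yl]-7-isopropyl-1,4-dimethyl-1,2,3,8a-tetrahydroazulen-1-ol, racemic, C1' epimer drawn arbitrarily | C[C@]1(O)C[C@@H](C4=C(C)c5c(C6OCCO6)ccc(C)c5C4=O)C2=C(C)C=CC(C(C)C)=C[C@@H]12
F2 | step 11 | 4-(1,3-dioxolan-2-yl)-2-(7-isopropyl-1,4-dimethyl-3,8a-dihydroazulen-3-yl)-3,7-dimethyl-1H-inden-1-one, racemic | CC1=C[C@@H](C4=C(C)c5c(C6OCCO6)ccc(C)c5C4=O)C2=C(C)C=CC(C(C)C)=C[C@@H]12
F3 | step 7 | methyl (E)-3-(5-isopropyl-2-methylphenyl)prop-2-enoate | COC(=O)/C=C/c1cc(C(C)C)ccc1C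
F4 | step 7 | methyl 3-(5-isopropyl-2-methylphenyl)-3-(4,4,5,5-tetramethyl-1,3,2-dioxaborolan-2-yl)propanoate, racemic | COC(=O)C[C@H](c1cc(C(C)C)ccc1C)B1OC(C)(C)C(C)(C)O1
F5 | step 10 | 7-isopropyl-1,4-dimethylazulene (guaiazulene, commercial) | Cc1ccc2c(C)ccc(C(C)C)cc12
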